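**Strategy.** The route rests on cutting the C6–C7 bond of the seven-membered ring. In ferugin the C6 carbinol is homoallylic to the exocyclic C8=C14 methylene through C7, which is the signature of a type 2 carbonyl-ene reaction. A Me2AlCl-promoted ene cyclisation of a C6 aldehyde on C5 with a 2-propenyl group on C9 therefore closes the hydroazulene and sets the C6 hydroxyl and the methylene in one operation. The precursor is a cyclopentane carrying, at C1, the methyl and a trans CH2–CH(OTBS)–C(CH3)=CH2 arm, at C4 the isopropyl and a silylated tertiary hydroxyl, and at C5 the formyl group; it comes from 3-methylcyclopentenone by asymmetric conjugate addition of a bulky 1-silylvinyl group.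

Key step: step 12

**Remarks on the chemistry**
- Daucane numbering is used throughout: C1 quaternary carbon (methyl C15), C2/C3 ring CH2, C4 isopropyl carbinol, C5 ring CH, C6 the one-carbon arm on C5, C10/C9 the two-carbon arm on C1, C8 the central 2-propenyl carbon, C7 its CH2, C14 its methyl. The face of the five-membered ring that carries the C1 methyl is called β, the other α.
- A plain vinyl group is about as large as the C1 methyl and cannot steer the C5 substituent. A 1-(trimethylsilyl)vinyl group is used in its place and loses silicon on the way to the C9 aldehyde.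
- A Grignard addition at C9 would not be stereoselective, so C9 is set by a catalyst-controlled ketone reduction.
- Assumption: isopropylmagnesium chloride, isopropenylmagnesium bromide and 37% aqueous formaldehyde are bought as commercial solutions. L* is an enantiopure sulfonate-bearing imidazolinium salt (N-heterocyclic carbene precursor); the enantiomer that gives the (S) quaternary centre is used.

**Route**

Step 1
Reactants: 1 3-methylcyclopent-2-en-1-one; 2 ethynyltrimethylsilane
Product: 5 triethyl({(3S)-3-methyl-3-[1-(trimethylsilyl)ethenyl]cyclopent-1-en-1-yl}oxy)silane, via vinylalane 3 (not isolated), via aluminium enolate 4 (not isolated)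
Conditions: iBu2AlH, hexanes/THF, 55 °C; then 1, Cu(OTf)2 (5 mol%), L* (5 mol%), THF, −78 → −15 °C; then Et3SiOTf, −78 → 0 °C
Reagents that add atoms: triethylsilyl trifluoromethanesulfonate, CC[Si](CC)(CC)OS(=O)(=O)C(F)(F)F
Why: Copper-catalysed asymmetric conjugate addition: hydroalumination puts aluminium on the silicon-bearing alkyne carbon, the chiral carbene–copper catalyst delivers the 1-silylvinyl group to one face of the enone β-carbon and so sets the C1 quaternary centre under catalyst control, and the silyl triflate captures the aluminium enolate on oxygen so that the C4=C5 regiochemistry is kept.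

Step 2
Reactants: 5 silyl enol ether; 6 formaldehyde (37% aqueous)
Product: 7 (2S,3S)-2-(hydroxymethyl)-3-methyl-3-[1-(trimethylsilyl)ethenyl]cyclopentan-1-one
Conditions: aq. HCHO, Yb(OTf)3 (10 mol%), THF, rt
Reagents that add atoms: none
Why: Mukaiyama aldol reaction with formaldehyde under lanthanide triflate catalysis: the small electrophile should reach C5 from the face opposite the bulky 1-silylvinyl group on the neighbouring C1, which places the hydroxymethyl group (C6) cis to the C1 methyl.

Step 3
Reactants: 7 hydroxy ketone
Product: 8 (2S,3S)-3-methyl-2-[(triethylsilyloxy)methyl]-3-[1-(trimethylsilyl)ethenyl]cyclopentan-1-one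
Conditions: Et3SiCl, imidazole, CH2Cl2, 0 °C
Reagents that add atoms: chlorotriethylsilane, CC[Si](CC)(CC)Cl
Why: Standard silylation of a primary alcohol under mild base, which guards the β-hydroxy ketone against retro-aldol cleavage and installs the group that is oxidised off in step 11.

Step 4
Reactants: 8 silyloxy ketone; 9 isopropylmagnesium chloride
Product: 10 (1R,2S,3S)-3-methyl-1-(propan-2-yl)-2-[(triethylsilyloxy)methyl]-3-[1-(trimethylsilyl)ethenyl]cyclopentan-1-ol
Conditions: iPrMgCl, LaCl3·2LiCl, THF, 0 °C; aq. NH4Cl
Reagents that add atoms: none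
Why: Lanthanum-promoted Grignard 1,2-addition suppresses enolisation and β-hydride reduction of the hindered ketone, and the nucleophile should enter C4 from the α face, anti to the adjacent C5 side chain and to the pseudoaxial C1 methyl, so that isopropyl ends trans and the hydroxyl cis to C6.

Step 5
Reactants: 10 tertiary alcohol
Product: 12 primary alcohol in which the C1 arm is CH(SiMe3)–CH2OH (C9 hydroxyl; both C10 epimers), via alkylborane 11 (not isolated)
Conditions: BH3·THF, THF, 0 °C → rt; then NaOH, H2O2, 0 °C
Reagents that add atoms: hydrogen peroxide, OO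
Why: Hydroboration–oxidation of a 1,1-disubstituted vinylsilane places boron and then oxygen on the terminal carbon (C9) for steric reasons, and the transient C10 stereocentre is of no consequence because silicon is removed in step 6.

Step 6
Reactants: 12 β-hydroxysilane
Product: 14 aldehyde in which the C1 arm is CH2–CHO (C9 aldehyde; C4 hydroxyl free; C6 triethylsilyl ether), via silyl aldehyde 13 (not isolated)
Conditions: Dess–Martin periodinane, NaHCO3, CH2Cl2, 0 °C → rt; then K2CO3 (cat.), MeOH, 0 °C
Reagents that add atoms: none
Why: Dess–Martin oxidation gives an α-trimethylsilyl aldehyde whose C–Si bond is cleaved by methoxide at silicon with the aldehyde enolate as leaving group (desilylation of an α-silyl carbonyl compound), so that C10 becomes CH2 while the tertiary hydroxyl cannot be oxidised.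

Step 7
Reactants: 14 aldehyde; 15 isopropenylmagnesium bromide
Product: 16 allylic alcohols with the C1 arm CH2–CH(OH)–C(CH3)=CH2 (both C9 epimers)
Conditions: CH2=C(CH3)MgBr (2.5 equiv), THF, −78 → 0 °C; aq. NH4Cl
Reagents that add atoms: none
Why: Grignard addition to an unhindered aldehyde (one extra equivalent is taken up by the tertiary hydroxyl); no control at C9 is sought because step 8 removes the centre.

Step 8
Reactants: 16 allylic alcohols
Product: 17 enone with the C1 arm CH2–C(=O)–C(CH3)=CH2
Conditions: Dess–Martin periodinane, NaHCO3, CH2Cl2, 0 °C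
Reagents that add atoms: none
Why: Dess–Martin oxidation of a secondary allylic alcohol under buffered, neutral conditions that leave the tertiary alcohol and the silyl ether untouched.

Step 9
Reactants: 17 enone
Product: 18 (9S)-allylic alcohol with the C1 arm CH2–CH(OH)–C(CH3)=CH2
Conditions: (R)-2-methyl-CBS-oxazaborolidine (20 mol%), catecholborane, toluene, −78 °C
Reagents that add atoms: none
Why: Corey–Bakshi–Shibata reduction: the catalyst treats the 2-propenyl group as the large and the CH2 group as the small substituent, so the (R)-oxazaborolidine should give the (9S) alcohol under reagent control, and catecholborane at low temperature leaves the alkene untouched.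

Step 10
Reactants: 18 diol
Product: 20 fully silylated triol (C6–OSiEt3; C4–OSiEt3; C9–OTBS), via C9 TBS ether 19 (not isolated)
Conditions: tBuMe2SiOTf (1.05 equiv), 2,6-lutidine, CH2Cl2, −78 °C; then Et3SiOTf, −78 → 0 °C
Reagents that add atoms: tert-butyldimethylsilyl trifluoromethanesulfonate, CC(C)(C)[Si](C)(C)OS(=O)(=O)C(F)(F)F; triethylsilyl trifluoromethanesulfonate, CC[Si](CC)(CC)OS(=O)(=O)C(F)(F)F
Why: Silyl triflate/lutidine silylation in which the bulky TBS triflate at −78 °C should react only with the secondary allylic hydroxyl, after which the smaller triethylsilyl triflate caps the hindered tertiary hydroxyl.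

Step 11
Reactants: 20 tris(silyl) ether
Product: 21 aldehyde (C5–CHO; C4–OSiEt3; C1 arm CH2–CH(OTBS)–C(CH3)=CH2)
Conditions: (COCl)2, DMSO, CH2Cl2, −78 → −40 °C; then Et3N, −78 → 0 °C
Reagents that add atoms: none
Why: Swern oxidation of a primary triethylsilyl ether: the chlorosulfonium reagent attacks the least hindered, primary silyl ether oxygen and the alkoxysulfonium salt collapses to the aldehyde with base, while the tertiary triethylsilyl and secondary TBS ethers are inert and C5, whose formyl group already lies trans to both larger neighbours, has no driving force to epimerise.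

Step 12
Reactants: 21 aldehyde
Product: 22 bicyclic (6S)-alcohol with C8 exocyclic methylene, C4–OSiEt3 and C9–OTBS
Conditions: Me2AlCl (2 equiv), CH2Cl2, −78 → −20 °C; aq. potassium sodium tartrate
Reagents that add atoms: none
Why: Me2AlCl binds the C6 aldehyde, C7 (the terminal CH2 of the 2-propenyl group) adds to C6 while a hydrogen of the C14 methyl passes to oxygen through a six-centre ene transition state, and the alcohol–aluminium complex then loses methane to a stable alkoxide, so no proton remains to isomerise the new alkene. The closest known reaction type is the Me2AlCl-promoted intramolecular type 2 carbonyl-ene cyclisation of aldehydes onto 1,1-disubstituted alkenes, which gives 3-methylenecycloalkanols. The seven-membered ring closes in the exo mode at the carbonyl (7-exo-trig) with the central ene carbon C8 inside the tether, which is why hydroxyl and exocyclic methylene appear together. The only new stereocentre, C6, is controlled by C5: the formyl group should react in the rotamer with C=O syn to C5–H and the formyl hydrogen between the two quaternary carbons, and the alkene, tethered through C1, attacks anti to C4, which places the aluminium-bound oxygen equatorial and away from the axial C1 methyl (6S). The step needs ene reactivity in preference to cationic Prins pathways and to β-elimination of the C4 silyloxy group, and hydrogen transfer from C14 in preference to C9–H; the methane-releasing Lewis acid at low temperature, the silyl cap on the C4 oxygen (which also blocks retro-aldol cleavage) and the exocyclic position of the methyl secure these.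

Step 13
Reactants: 23 4-hydroxybenzoic acid
Product: 24 tert-butyldimethylsilyl 4-(tert-butyldimethylsilyloxy)benzoate
Conditions: tBuMe2SiCl (2.2 equiv), imidazole, DMF, rt
Reagents that add atoms: tert-butylchlorodimethylsilane, CC(C)(C)[Si](C)(C)Cl
Why: Imidazole-mediated silylation of both acidic hydroxyl groups, giving a silyl ester that is activated directly in step 14.

Step 14
Reactants: 24 bis(silyl) compound
Product: 25 4-(tert-butyldimethylsilyloxy)benzoyl chloride
Conditions: (COCl)2, DMF (cat.), CH2Cl2, 0 °C → rt
Reagents that add atoms: oxalyl chloride, ClC(=O)C(Cl)=O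
Why: Vilsmeier-type activation converts a silyl ester directly into the acid chloride with loss of the silyl chloride, so no HCl is formed and the aryl silyl ether survives.

Step 15
Reactants: 22 bicyclic alcohol; 25 acid chloride
Product: 26 silylated ferugin (C6 4-(TBS-oxy)benzoate; C4–OSiEt3; C9–OTBS)
Conditions: Et3N, DMAP, CH2Cl2, rt → 40 °C
Reagents that add atoms: none
Why: DMAP-catalysed acylation of the only free hydroxyl, the equatorial C6 alcohol, by the acid chloride, with retention at C6.

Step 16
Reactants: 26 silylated ester
Product: 27 ferugin, (1R,4R,5S,6S,9S)-4,9-dihydroxydauc-8(14)-en-6-yl 4-hydroxybenzoate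
Conditions: Bu4NF, AcOH, THF, 0 °C → rt
Reagents that add atoms: none
Why: Fluoride cleaves the aryl, secondary and tertiary silyl ethers in one operation, and acetic acid buffering keeps phenoxide and alkoxides from attacking or shifting the benzoate.

**Compound list**

1 | 3-methylcyclopent-2-en-1-one | CC1=CC(=O)CC1 | starting material
2 | ethynyltrimethylsilane | C#C[Si](C)(C)C | starting material
3 | diisobutyl[1-(trimethylsilyl)ethenyl]alane | C=C([Si](C)(C)C)[Al](CC(C)C)CC(C)C | intermediate (not isolated)
4 | diisobutylaluminium enolate of (S)-3-methyl-3-[1-(trimethylsilyl)ethenyl]cyclopentanone (C4=C5 enolate) | CC(C)C[Al](CC(C)C)OC1=C[C@](C)(CC1)C(=C)[Si](C)(C)C | intermediate (not isolated)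
5 | triethyl({(3S)-3-methyl-3-[1-(trimethylsilyl)ethenyl]cyclopent-1-en-1-yl}oxy)silane | CC[Si](CC)(CC)OC1=C[C@](C)(CC1)C(=C)[Si](C)(C)C | intermediate
6 | formaldehyde | C=O | starting material
7 | (2S,3S)-2-(hydroxymethyl)-3-methyl-3-[1-(trimethylsilyl)ethenyl]cyclopentan-1-one | OC[C@@H]1[C@](C)(CCC1=O)C(=C)[Si](C)(C)C | intermediate
8 | (2S,3S)-3-methyl-2-[(triethylsilyloxy)methyl]-3-[1-(trimethylsilyl)ethenyl]cyclopentan-1-one | CC[Si](CC)(CC)OC[C@@H]1[C@](C)(CCC1=O)C(=C)[Si](C)(C)C | intermediate
9 | isopropylmagnesium chloride | CC(C)[Mg]Cl | starting material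
10 | (1R,2S,3S)-3-methyl-1-(propan-2-yl)-2-[(triethylsilyloxy)methyl]-3-[1-(trimethylsilyl)ethenyl]cyclopentan-1-ol | CC[Si](CC)(CC)OC[C@@H]1[C@](C)(CC[C@@]1(O)C(C)C)C(=C)[Si](C)(C)C | intermediate
11 | alkylborane from 10 (C1 arm CH(SiMe3)–CH2–BH2, drawn as the monoalkylborane) | CC[Si](CC)(CC)OC[C@@H]1[C@](C)(CC[C@@]1(O)C(C)C)C(CB)[Si](C)(C)C | intermediate (not isolated)
12 | primary alcohol with C1 arm CH(SiMe3)–CH2OH (both C10 epimers), otherwise as 10 | CC[Si](CC)(CC)OC[C@@H]1[C@](C)(CC[C@@]1(O)C(C)C)C(CO)[Si](C)(C)C | intermediate
13 | α-silyl aldehyde with C1 arm CH(SiMe3)–CHO | CC[Si](CC)(CC)OC[C@@H]1[C@](C)(CC[C@@]1(O)C(C)C)C(C=O)[Si](C)(C)C | intermediate (not isolated)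
14 | C9 aldehyde with C1 arm CH2–CHO; C4–OH β, isopropyl α, C6–OSiEt3 on the β face | CC[Si](CC)(CC)OC[C@@H]1[C@](C)(CC[C@@]1(O)C(C)C)CC=O | intermediate
15 | isopropenylmagnesium bromide | CC(=C)[Mg]Br | starting material
16 | allylic alcohols with C1 arm CH2–CH(OH)–C(CH3)=CH2 (C9 epimers) | CC[Si](CC)(CC)OC[C@@H]1[C@](C)(CC[C@@]1(O)C(C)C)CC(O)C(C)=C | intermediate
17 | enone with C1 arm CH2–C(=O)–C(CH3)=CH2 | CC[Si](CC)(CC)OC[C@@H]1[C@](C)(CC[C@@]1(O)C(C)C)CC(=O)C(C)=C | intermediate
18 | (9S)-allylic alcohol (C4–OH and C9–OH free, C6–OSiEt3) | CC[Si](CC)(CC)OC[C@@H]1[C@](C)(CC[C@@]1(O)C(C)C)C[C@H](O)C(C)=C | intermediate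
19 | C9 TBS ether of 18 (C4–OH free) | CC[Si](CC)(CC)OC[C@@H]1[C@](C)(CC[C@@]1(O)C(C)C)C[C@H](O[Si](C)(C)C(C)(C)C)C(C)=C | intermediate (not isolated)
20 | tris(silyl) ether (C6–OSiEt3, C4–OSiEt3, C9–OTBS) | CC[Si](CC)(CC)OC[C@@H]1[C@](C)(CC[C@@]1(O[Si](CC)(CC)CC)C(C)C)C[C@H](O[Si](C)(C)C(C)(C)C)C(C)=C | intermediate
21 | cyclopentanecarbaldehyde, ene precursor (C5–CHO, C4–OSiEt3, C9–OTBS, 2-propenyl on C9) | O=C[C@@H]1[C@](C)(CC[C@@]1(O[Si](CC)(CC)CC)C(C)C)C[C@H](O[Si](C)(C)C(C)(C)C)C(C)=C | intermediate
22 | (1R,4R,5S,6S,9S)-9-(tert-butyldimethylsilyloxy)-4-(triethylsilyloxy)dauc-8(14)-en-6-ol | C=C1C[C@H](O)[C@@H]2[C@](C)(CC[C@@]2(O[Si](CC)(CC)CC)C(C)C)C[C@@H]1O[Si](C)(C)C(C)(C)C | intermediate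
23 | 4-hydroxybenzoic acid | OC(=O)c1ccc(O)cc1 | starting material
24 | tert-butyldimethylsilyl 4-(tert-butyldimethylsilyloxy)benzoate | CC(C)(C)[Si](C)(C)OC(=O)c1ccc(O[Si](C)(C)C(C)(C)C)cc1 | intermediate
25 | 4-(tert-butyldimethylsilyloxy)benzoyl chloride | CC(C)(C)[Si](C)(C)Oc1ccc(cc1)C(Cl)=O | intermediate
26 | silylated ferugin: C6 4-(tert-butyldimethylsilyloxy)benzoate of 22 | C=C1C[C@H](OC(=O)c3ccc(O[Si](C)(C)C(C)(C)C)cc3)[C@@H]2[C@](C)(CC[C@@]2(O[Si](CC)(CC)CC)C(C)C)C[C@@H]1O[Si](C)(C)C(C)(C)C | intermediate
27 | ferugin, (1R,4R,5S,6S,9S)-4,9-dihydroxydauc-8(14)-en-6-yl 4-hydroxybenzoate | C=C1C[C@H](OC(=O)c2ccc(O)cc2)[C@@H]2[C@](C)(CC[C@@]2(O)C(C)C)C[C@@H]1O | target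

**Count**

Total steps: 16. Longest linear sequence: 14 (steps 1–12, 15, 16); steps 13 and 14 form the short acyl branch.

**Steps most likely to fail**

1. Step 12 (key step). What may go wrong: the alkene may add to the other face of the aluminium-bound aldehyde, so that the hydroxyl is formed axial at C6; competing Prins-type chloride or methyl capture would lower the return. Fallback: setting out from aldehyde 21, the cyclisation is run as before and the 6-epi alcohol F1 is taken on. 4-(tert-Butyldimethylsilyloxy)benzoic acid F2 is freed from silyl ester 24 (K2CO3, MeOH/THF/H2O, then mild acid). F1 and F2 are joined under Mitsunobu conditions (PPh3, DIAD, toluene, 0 °C → rt), which esterifies with inversion at C6 and comes back to the route at ester 26.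

2. Step 1. What may go wrong: silyl transfer to the hindered diisobutylaluminium enolate may be slow, so that protonation on work-up returns the ketone and the regiochemical handle for C5 is lost. Fallback: setting out from 1 and 2 (through 3 and 4 as before), enolate 4 is acetylated with Ac2O to the enol acetate F3. Two equivalents of MeLi (THF, 0 °C) release the lithium enolate F4, which is treated with gaseous formaldehyde 6 at −78 °C; this aldol reaction comes back to the route at hydroxy ketone 7. Should the enantiomeric purity fall short, the catalyst-controlled reduction of step 9 turns the minor enantiomer into a diastereomer of 18 that should be removable by chromatography.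

3. Step 6. What may go wrong: Peterson-type loss of silicon and oxygen from the β-hydroxysilane during oxidation, or incomplete C-desilylation of the α-silyl aldehyde together with erosion of the primary silyl ether in basic methanol. Fallback: setting out from 12, the Peterson elimination is carried out on purpose (KH, THF, 0 °C) to give the vinyl compound F5. Hydroboration with 9-BBN gives the B-alkyl-9-borabicyclo[3.3.1]nonane F6, oxidation (NaOH, H2O2) gives the primary alcohol F7, and Dess–Martin oxidation comes back to the route at aldehyde 14.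

**Further compounds**

F1 | step 12 | 6-epi alcohol, (6R) epimer of 22 | C=C1C[C@@H](O)[C@@H]2[C@](C)(CC[C@@]2(O[Si](CC)(CC)CC)C(C)C)C[C@@H]1O[Si](C)(C)C(C)(C)C
F2 | step 12 | 4-(tert-butyldimethylsilyloxy)benzoic acid | CC(C)(C)[Si](C)(C)Oc1ccc(cc1)C(=O)O
F3 | step 1 | (3S)-3-methyl-3-[1-(trimethylsilyl)ethenyl]cyclopent-1-en-1-yl acetate | CC(=O)OC1=C[C@](C)(CC1)C(=C)[Si](C)(C)C
F4 | step 1 | lithium enolate of (S)-3-methyl-3-[1-(trimethylsilyl)ethenyl]cyclopentanone (C4=C5) | [Li]OC1=C[C@](C)(CC1)C(=C)[Si](C)(C)C
F5 | step 6 | vinyl compound (C1 arm CH=CH2, otherwise as 10) | CC[Si](CC)(CC)OC[C@@H]1[C@](C)(CC[C@@]1(O)C(C)C)C=C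
F6 | step 6 | B-alkyl-9-borabicyclo[3.3.1]nonane from F5 (C1 arm CH2–CH2–B) | CC[Si](CC)(CC)OC[C@@H]1[C@](C)(CC[C@@]1(O)C(C)C)CCB2C3CCCC2CCC3
F7 | step 6 | primary alcohol (C1 arm CH2–CH2OH) | CC[Si](CC)(CC)OC[C@@H]1[C@](C)(CC[C@@]1(O)C(C)C)CCO
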